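**Retrosynthetic overview**
- No ring is formed; both benzene rings are bought intact.
- Key disconnection: the C(=O)–Cα bond of the enone, made from an acyl anion equivalent (the Breslow intermediate of 4-geranyloxy-2-hydroxybenzaldehyde) and a vinyl cation equivalent (an (E)-styryl(phenyl)iodonium salt). Both carbons are electrophilic in their native state.
- The iodonium salt comes from 4-ethynylphenyl acetate by hydroboration (fixes the E geometry) and boron-to-iodine exchange.
- The aldehyde comes from 2,4-dihydroxybenzaldehyde and geranyl bromide by 4-O-selective alkylation. The one protecting group (aryl acetate) is removed in the pot of the key step.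

Assumption: the target has no stereocentre, so "single enantiomer" is read as the single (2E)-geranyl, (E)-enone isomer drawn; 4-ethynylphenyl acetate is taken as a catalogue compound.

**Route**

Step 1
Reactants: 1 2,4-dihydroxybenzaldehyde; 2 geranyl bromide [(2E)-1-bromo-3,7-dimethylocta-2,6-diene]
Product: 3 4-{[(2E)-3,7-dimethylocta-2,6-dien-1-yl]oxy}-2-hydroxybenzaldehyde
Conditions: 2 (1.05 equiv), CsHCO3 (1.5 equiv), MeCN, 60 °C
Reagents that add atoms: none
Why: Williamson ether synthesis (SN2 at the primary allylic bromide, E-alkene untouched); the 2-OH is tied up in a hydrogen bond to the formyl group, so the weak base ionises and alkylates only the 4-OH.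

Step 2
Reactants: 4 4-ethynylphenyl acetate
Product: 6 (E)-[2-(4-acetoxyphenyl)ethenyl]boronic acid, via catechol alkenylboronate 5 (not isolated)
Conditions: catecholborane (1.1 equiv), Cy2BH (5 mol%), THF, rt; then H2O, rt; crystallise
Reagents that add atoms: catecholborane, B1Oc2ccccc2O1; water, O
Why: Dialkylborane-catalysed hydroboration of the terminal alkyne is a syn, anti-Markovnikov addition that sets the E-alkenylboron geometry, and water hydrolyses the catechol ester while the aryl acetate survives.

Step 3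
Reactants: 6 (E)-[2-(4-acetoxyphenyl)ethenyl]boronic acid
Product: 7 (E)-[2-(4-acetoxyphenyl)ethenyl](phenyl)iodonium tetrafluoroborate
Conditions: PhI(OAc)2 (1.1 equiv), BF3·OEt2 (1.1 equiv), CH2Cl2, 0 °C; then satd aq NaBF4; precipitate with Et2O
Reagents that add atoms: (diacetoxyiodo)benzene, CC(=O)OI(OC(C)=O)c1ccccc1; sodium tetrafluoroborate, [Na+].F[B-](F)(F)F
Why: BF3-promoted boron-to-trivalent-iodine exchange (ipso substitution of the alkenylboronic acid) proceeds with retention of the E geometry, and anion metathesis gives the crystalline tetrafluoroborate.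

Step 4
Reactants: 3 4-{[(2E)-3,7-dimethylocta-2,6-dien-1-yl]oxy}-2-hydroxybenzaldehyde; 7 (E)-[2-(4-acetoxyphenyl)ethenyl](phenyl)iodonium tetrafluoroborate
Product: 10 (2E)-1-(4-{[(2E)-3,7-dimethylocta-2,6-dien-1-yl]oxy}-2-hydroxyphenyl)-3-(4-hydroxyphenyl)prop-2-en-1-one, via Breslow intermediate 8 (not isolated), via chalcone acetate 9 (not isolated)
Conditions: 3 (1.2 equiv), 7 (1.0 equiv), 2-(pentafluorophenyl)-6,7-dihydro-5H-pyrrolo[2,1-c][1,2,4]triazol-2-ium tetrafluoroborate (15 mol%), TMEDA (1.2 equiv), THF, −40 °C to 0 °C; then MeOH, K2CO3 (2 equiv), rt, 1 h; aq NH4Cl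
Reagents that add atoms: none
Why: Proposed new method: the triazolylidene adds to the formyl group of 3 and proton transfer gives Breslow intermediate 8, an acyl anion equivalent whose nucleophilic carbon attacks the iodine-bearing vinyl carbon of 7 (ligand coupling at trivalent iodine, retention of E) with loss of PhI and release of the carbene to give enone 9, after which K2CO3/MeOH transesterifies the aryl acetate to 10; the closest known reaction type is the carbene-catalysed C–H vinylation, alkynylation and arylation of aryl aldehydes with vinyl-, alkynyl- and diaryliodonium salts, here stretched to an electron-rich salicylaldehyde with a free hydrogen-bonded phenol (7 is kept limiting so no iodonium salt remains when the phenoxides are formed).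

**Compound list**

1 | 2,4-dihydroxybenzaldehyde | O=Cc1ccc(O)cc1O | starting material
2 | geranyl bromide, (2E)-1-bromo-3,7-dimethylocta-2,6-diene | CC(C)=CCC/C(C)=C/CBr | starting material
3 | 4-{[(2E)-3,7-dimethylocta-2,6-dien-1-yl]oxy}-2-hydroxybenzaldehyde | CC(C)=CCC/C(C)=C/COc1ccc(C=O)c(O)c1 | intermediate
4 | 4-ethynylphenyl acetate | CC(=O)Oc1ccc(C#C)cc1 | starting material
5 | 4-[(E)-2-(1,3,2-benzodioxaborol-2-yl)ethenyl]phenyl acetate (catechol alkenylboronate) | CC(=O)Oc1ccc(/C=C/B2Oc3ccccc3O2)cc1 | intermediate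
6 | (E)-[2-(4-acetoxyphenyl)ethenyl]boronic acid | CC(=O)Oc1ccc(/C=C/B(O)O)cc1 | intermediate
7 | (E)-[2-(4-acetoxyphenyl)ethenyl](phenyl)iodonium tetrafluoroborate | CC(=O)Oc1ccc(/C=C/[I+]c2ccccc2)cc1.F[B-](F)(F)F | intermediate
8 | Breslow intermediate: enaminol from 3 and 2-(pentafluorophenyl)-6,7-dihydro-5H-pyrrolo[2,1-c][1,2,4]triazol-3-ylidene, aryl(hydroxy)methylidene at C3 of the triazoline | CC(C)=CCC/C(C)=C/COc1ccc(C(O)=C2N(c3c(F)c(F)c(F)c(F)c3F)N=C3CCCN23)c(O)c1 | intermediate
9 | 4-[(1E)-3-(4-{[(2E)-3,7-dimethylocta-2,6-dien-1-yl]oxy}-2-hydroxyphenyl)-3-oxoprop-1-en-1-yl]phenyl acetate | CC(C)=CCC/C(C)=C/COc1ccc(C(=O)/C=C/c2ccc(OC(C)=O)cc2)c(O)c1 | intermediate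
10 | (2E)-1-(4-{[(2E)-3,7-dimethylocta-2,6-dien-1-yl]oxy}-2-hydroxyphenyl)-3-(4-hydroxyphenyl)prop-2-en-1-one | CC(C)=CCC/C(C)=C/COc1ccc(C(=O)/C=C/c2ccc(O)cc2)c(O)c1 | target

**Step count**

Total steps: 4. Longest linear sequence: 3 steps (4 → 6 → 7 → 10); the other branch is 1 → 3 → 10.

**Steps most likely to fail, with fallbacks**

Step 4, the carbene-catalysed vinylation, is the riskiest. The phenol of 3 is partly ionised by the amine, which deactivates the aldehyde and offers an oxygen nucleophile to 7; the electron-rich aldehyde may form its Breslow intermediate slowly; and 7 can collapse to the alkyne under base. The fallback sets out from 3 and comes back at 10. Silylation of 3 (TBSCl, imidazole, DMF, rt) gives 2-[(tert-butyldimethylsilyl)oxy]-4-{[(2E)-3,7-dimethylocta-2,6-dien-1-yl]oxy}benzaldehyde F1, which has no acidic OH and no hydrogen bond to the formyl group. F1 is coupled with 7 under the same carbene catalysis, through the corresponding Breslow intermediate F2, to 4-[(1E)-3-(2-[(tert-butyldimethylsilyl)oxy]-4-{[(2E)-3,7-dimethylocta-2,6-dien-1-yl]oxy}phenyl)-3-oxoprop-1-en-1-yl]phenyl acetate F3. K2CO3 in MeOH then removes the aryl silyl ether and the acetate in one operation to give 10.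

Step 3, the boron-to-iodine exchange, can fail by protodeboronation or acid-promoted oligomerisation of the styrylboronic acid under BF3, or the salt may not crystallise. The fallback sets out from 4 and comes back at 7, with silicon as the vinyl-metal handle. Hydrosilylation of 4 with Et3SiH (Pt2[(CH2=CHSiMe2)2O]3, P(t-Bu)3, THF, rt) gives (E)-4-[2-(triethylsilyl)ethenyl]phenyl acetate F4. Silicon-to-iodine exchange with iodosylbenzene and BF3·OEt2 in CH2Cl2 at 0 °C, followed by aqueous NaBF4, gives 7 with retention of geometry.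

Step 2, the hydroboration, can give some internal regioisomer, partial reduction of the aryl acetate, or losses on hydrolysis and crystallisation. The fallback sets out from 4 and comes back at 6. Hydroboration with pinacolborane catalysed by Cp2Zr(H)Cl (5 mol%, Et3N, 60 °C) gives the chromatographable 4-[(E)-2-(4,4,5,5-tetramethyl-1,3,2-dioxaborolan-2-yl)ethenyl]phenyl acetate F5. Oxidative cleavage of the pinacol with NaIO4 and NH4OAc in acetone–water at rt gives 6.

**Further compounds**

F1 | step 4 | 2-[(tert-butyldimethylsilyl)oxy]-4-{[(2E)-3,7-dimethylocta-2,6-dien-1-yl]oxy}benzaldehyde | CC(C)=CCC/C(C)=C/COc1ccc(C=O)c(O[Si](C)(C)C(C)(C)C)c1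
F2 | step 4 | Breslow intermediate from F1 and 2-(pentafluorophenyl)-6,7-dihydro-5H-pyrrolo[2,1-c][1,2,4]triazol-3-ylidene | CC(C)=CCC/C(C)=C/COc1ccc(C(O)=C2N(c3c(F)c(F)c(F)c(F)c3F)N=C3CCCN23)c(O[Si](C)(C)C(C)(C)C)c1
F3 | step 4 | 4-[(1E)-3-(2-[(tert-butyldimethylsilyl)oxy]-4-{[(2E)-3,7-dimethylocta-2,6-dien-1-yl]oxy}phenyl)-3-oxoprop-1-en-1-yl]phenyl acetate | CC(C)=CCC/C(C)=C/COc1ccc(C(=O)/C=C/c2ccc(OC(C)=O)cc2)c(O[Si](C)(C)C(C)(C)C)c1
F4 | step 3 | (E)-4-[2-(triethylsilyl)ethenyl]phenyl acetate | CC[Si](CC)(CC)/C=C/c1ccc(OC(C)=O)cc1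
F5 | step 2 | 4-[(E)-2-(4,4,5,5-tetramethyl-1,3,2-dioxaborolan-2-yl)ethenyl]phenyl acetate | CC(=O)Oc1ccc(/C=C/B2OC(C)(C)C(C)(C)O2)cc1
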